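**Plan**
- Retrosynthesis (side chain numbered C1′ at the benzylic carbon to C17′ at the methyl): after removing the MOM and TBS groups, cut the vinyl–allyl bond C9′–C10′ and, in the same operation, C7′–C8′, which reduces the cis C8′=C9′ unit to acetylene.
- Enabling feature: the cis CH=CH unit C8′=C9′ sits between the sp3 carbon C7′ and the doubly allylic methylene C10′. It is therefore the retron of syn-carbocupration of HC≡CH by an alkyl cuprate, followed by capture with a primary Z-allylic bromide.
- Further cuts: C11′=C12′ (Z-selective cross-metathesis), C14′–C15′ (epoxide opening) and aryl–C1′ (Cu-catalysed Grignard coupling); the resorcinol ring is bought and no ring is formed.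
- Forward: aryl-heptyl iodide 6 (3 steps) and (S,Z)-allylic bromide 13 (4 steps) are joined with acetylene in one pot, then one acidic global deprotection gives the target.
- Stereochemistry: C16′ (S) comes from (S)-propylene oxide and is never touched; C11′=C12′ (Z) from catalyst control; C8′=C9′ (Z) from syn-addition of C–Cu across acetylene.

Key step: step 8

Remark: but-3-enylmagnesium bromide (8) is taken as the commercial THF solution.

**Step 1**
Reactants: 1 5-bromobenzene-1,3-diol (5-bromoresorcinol)
Product: 2 1-bromo-3,5-bis(methoxymethoxy)benzene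
Conditions: NaH (2.4 equiv), MOMCl (2.4 equiv), DMF, 0 °C → rt
Reagents that add atoms: chloromethyl methyl ether (MOMCl), COCCl
Why: Williamson-type O-alkylation of both phenoxides gives the bis-MOM acetal, which should tolerate the Grignard, organolithium and cuprate steps and leave under mild acid at the end.

**Step 2**
Reactants: 2 1-bromo-3,5-bis(methoxymethoxy)benzene; 3 1,7-dibromoheptane
Product: 5 1-(7-bromoheptyl)-3,5-bis(methoxymethoxy)benzene, via arylmagnesium bromide 4 (not isolated)
Conditions: Mg, THF, reflux; then 3 (3 equiv), Li2CuCl4 (3 mol%), THF, −10 °C → rt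
Reagents that add atoms: none
Why: Kochi-type copper-catalysed sp2–sp3 coupling of an aryl Grignard reagent with a primary alkyl bromide, with excess dibromide to hold the reaction at mono-substitution.

**Step 3**
Reactants: 5 1-(7-bromoheptyl)-3,5-bis(methoxymethoxy)benzene
Product: 6 1-(7-iodoheptyl)-3,5-bis(methoxymethoxy)benzene
Conditions: NaI (3 equiv), acetone, reflux
Reagents that add atoms: sodium iodide, [Na+].[I-]
Why: Finkelstein exchange, driven by precipitation of NaBr, should give the primary iodide needed for clean iodine–lithium exchange.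

**Step 4**
Reactants: 7 (S)-2-methyloxirane ((S)-propylene oxide); 8 but-3-en-1-ylmagnesium bromide
Product: 9 (S)-hept-6-en-2-ol
Conditions: CuI (10 mol%), THF, −30 → 0 °C; sat. aq NH4Cl
Reagents that add atoms: none
Why: Copper-catalysed Grignard opening of the terminal epoxide occurs by SN2 attack at the unsubstituted carbon, so the C–O stereocentre is untouched and the (S) configuration is carried into the carbinol.

**Step 5**
Reactants: 9 (S)-hept-6-en-2-ol
Product: 10 (S)-tert-butyl(hept-6-en-2-yloxy)dimethylsilane
Conditions: TBSCl, imidazole, DMF, rt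
Reagents that add atoms: tert-butyldimethylsilyl chloride (TBSCl), CC(C)(C)[Si](C)(C)Cl
Why: Standard imidazole-promoted silylation of a secondary alcohol gives a TBS ether that is stable to the metathesis, bromination and cuprate steps and leaves with the MOM groups under acid.

**Step 6**
Reactants: 10 (S)-tert-butyl(hept-6-en-2-yloxy)dimethylsilane; 11 (Z)-but-2-ene-1,4-diol
Product: 12 (2Z,7S)-7-[(tert-butyldimethylsilyl)oxy]oct-2-en-1-ol
Conditions: Z-selective Ru catechothiolate carbene catalyst [Ru(NHC)(3,6-dichlorobenzene-1,2-dithiolato) o-isopropoxybenzylidene] (5 mol%), 11 (3 equiv), THF, 22 °C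
Reagents that add atoms: none
Why: Catalyst-controlled Z-selective olefin cross-metathesis of a terminal alkene with a cis-1,2-disubstituted diol partner, in which the metallacyclobutane substituents are forced syn away from the large NHC, should give the Z allylic alcohol directly; the remote stereocentre is unaffected.

**Step 7**
Reactants: 12 (2Z,7S)-7-[(tert-butyldimethylsilyl)oxy]oct-2-en-1-ol
Product: 13 tert-butyl{[(2S,6Z)-8-bromooct-6-en-2-yl]oxy}dimethylsilane
Conditions: CBr4, PPh3, CH2Cl2, 0 °C
Reagents that add atoms: carbon tetrabromide, BrC(Br)(Br)Br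
Why: Appel bromination (SN2 displacement of the alkoxyphosphonium by bromide at the primary allylic carbon) should retain the Z geometry at low temperature and leave the TBS ether intact.

**Step 8**
Reactants: 6 1-(7-iodoheptyl)-3,5-bis(methoxymethoxy)benzene; 14 acetylene (ethyne); 13 tert-butyl{[(2S,6Z)-8-bromooct-6-en-2-yl]oxy}dimethylsilane
Product: 18 tert-butyl{[(2S,6Z,9Z)-17-[3,5-bis(methoxymethoxy)phenyl]heptadeca-6,9-dien-2-yl]oxy}dimethylsilane, via alkyllithium 15 (not isolated), via lithium dialkylcuprate 16 (not isolated), via lithium bis-Z-alkenylcuprate 17 (not isolated)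
Conditions: 6 (2.0 equiv), t-BuLi (4.0 equiv), Et2O–pentane, −78 °C; CuBr·SMe2 (1.0 equiv), −78 → −35 °C; HC≡CH (2.0 equiv), −50 → −25 °C; 13 (1.0 equiv), THF, −78 → −20 °C; aq NH4Cl
Reagents that add atoms: none
Why: Iodine–lithium exchange gives the primary alkyllithium 15, which with CuBr·SMe2 forms the Gilman cuprate 16; each C–Cu bond then adds syn across acetylene through a four-centre transition state to give the (Z)-alkenyl cuprate 17 (C7′–C8′ formed, Cu on C9′), and this ate complex displaces bromide at the primary allylic carbon C10′ of 13 by oxidative addition/reductive elimination at copper, forming C9′–C10′ with retention at the alkenyl carbon. The closest known reaction type is the carbocupration of acetylene by lithium dialkylcuprates followed by allylation of the alkenyl cuprate, long used for cis-alkene pheromones. No ring is closed and no stereocentre is formed; the C16′ centre is a remote spectator. The new C8′=C9′ geometry is fixed as Z by the syn-addition and by the configurational stability of alkenylcopper species below −20 °C, while the C11′=C12′ Z geometry of 13 is carried through because substitution occurs at the sp3 α-carbon without a long-lived π-allyl intermediate. The selectivity required is α (SN2) over γ (SN2′) attack and a single acetylene insertion: the former is favoured by the unhindered CH2Br terminus and by using the diorganocuprate (not a monoorganocopper) with 13 limiting so that only the ate complex transfers a ligand, the latter by keeping the temperature at or below −25 °C. MOM and TBS ethers are inert to the organolithium and cuprate at these temperatures.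

**Step 9**
Reactants: 18 tert-butyl{[(2S,6Z,9Z)-17-[3,5-bis(methoxymethoxy)phenyl]heptadeca-6,9-dien-2-yl]oxy}dimethylsilane
Product: 19 Hansfordiol D, 5-[(8Z,11Z,16S)-16-hydroxyheptadeca-8,11-dien-1-yl]benzene-1,3-diol
Conditions: HCl (1 M in MeOH), MeOH, rt → 40 °C
Reagents that add atoms: none
Why: Acid-catalysed acetal exchange (both MOM groups) and solvolytic desilylation (TBS) in methanol remove all protecting groups in one operation; the skipped diene should not isomerise and the carbinol centre is not ionised under these conditions.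

**Compound list**
1 | 5-bromobenzene-1,3-diol | Oc1cc(O)cc(Br)c1 | starting material
2 | 1-bromo-3,5-bis(methoxymethoxy)benzene | COCOc1cc(Br)cc(OCOC)c1 | intermediate
3 | 1,7-dibromoheptane | BrCCCCCCCBr | starting material
4 | [3,5-bis(methoxymethoxy)phenyl]magnesium bromide | COCOc1cc([Mg]Br)cc(OCOC)c1 | intermediate
5 | 1-(7-bromoheptyl)-3,5-bis(methoxymethoxy)benzene | COCOc1cc(CCCCCCCBr)cc(OCOC)c1 | intermediate
6 | 1-(7-iodoheptyl)-3,5-bis(methoxymethoxy)benzene | COCOc1cc(CCCCCCCI)cc(OCOC)c1 | intermediate
7 | (S)-2-methyloxirane | C[C@H]1CO1 | starting material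
8 | but-3-en-1-ylmagnesium bromide | C=CCC[Mg]Br | starting material
9 | (S)-hept-6-en-2-ol | C[C@H](O)CCCC=C | intermediate
10 | (S)-tert-butyl(hept-6-en-2-yloxy)dimethylsilane | C[C@H](O[Si](C)(C)C(C)(C)C)CCCC=C | intermediate
11 | (Z)-but-2-ene-1,4-diol | OC/C=C\CO | starting material
12 | (2Z,7S)-7-[(tert-butyldimethylsilyl)oxy]oct-2-en-1-ol | C[C@H](O[Si](C)(C)C(C)(C)C)CCC/C=C\CO | intermediate
13 | tert-butyl{[(2S,6Z)-8-bromooct-6-en-2-yl]oxy}dimethylsilane | C[C@H](O[Si](C)(C)C(C)(C)C)CCC/C=C\CBr | intermediate
14 | acetylene (ethyne) | C#C | starting material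
15 | {7-[3,5-bis(methoxymethoxy)phenyl]heptyl}lithium | [Li]CCCCCCCc1cc(OCOC)cc(OCOC)c1 | intermediate
16 | lithium bis{7-[3,5-bis(methoxymethoxy)phenyl]heptyl}cuprate | [Li+].COCOc1cc(CCCCCCC[Cu-]CCCCCCCc2cc(OCOC)cc(OCOC)c2)cc(OCOC)c1 | intermediate
17 | lithium bis{(Z)-9-[3,5-bis(methoxymethoxy)phenyl]non-1-en-1-yl}cuprate | [Li+].COCOc1cc(CCCCCCC/C=C\[Cu-]/C=C\CCCCCCCc2cc(OCOC)cc(OCOC)c2)cc(OCOC)c1 | intermediate
18 | tert-butyl{[(2S,6Z,9Z)-17-[3,5-bis(methoxymethoxy)phenyl]heptadeca-6,9-dien-2-yl]oxy}dimethylsilane | C[C@H](O[Si](C)(C)C(C)(C)C)CCC/C=C\C/C=C\CCCCCCCc1cc(OCOC)cc(OCOC)c1 | intermediate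
19 | Hansfordiol D, 5-[(8Z,11Z,16S)-16-hydroxyheptadeca-8,11-dien-1-yl]benzene-1,3-diol | C[C@H](O)CCC/C=C\C/C=C\CCCCCCCc1cc(O)cc(O)c1 | target

**Totals**
Total step count: 9. Longest linear sequence: 6 steps (steps 4, 5, 6, 7, 8, 9, from (S)-propylene oxide).

**Steps most likely to fail, with fallbacks**

Step 8. The allylation may go partly by γ-attack (SN2′) on the allylic bromide, giving a branched 1,4-diene. The allyl geometry may also leak through a π-allyl copper species, a second acetylene may insert if the temperature rises, or the alkyllithium may metalate the ring position between the MOM groups before the cuprate forms. The fallback sets out from 6 (with 13) and comes back at 18. Alkylation of lithium acetylide–ethylenediamine with 6 in DMSO at rt should give 1,3-bis(methoxymethoxy)-5-(non-8-yn-1-yl)benzene F1. Copper-mediated sp–sp3 coupling of F1 with 13 (CuI, K2CO3, n-Bu4NCl, DMF, rt), an SN2 process that keeps the allyl geometry, should give the skipped enyne tert-butyl{[(2S,6Z)-17-[3,5-bis(methoxymethoxy)phenyl]heptadec-6-en-9-yn-2-yl]oxy}dimethylsilane F2. Lindlar semihydrogenation (Pd/CaCO3/Pb, quinoline, H2, EtOAc) should then give 18.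

Step 6. Z-selectivity may erode through secondary metathesis, or the catalyst may decompose through methylidene formation by ethylene, leaving low conversion and homodimer. The fallback sets out from 10 and comes back at 12. Ozonolysis (O3, CH2Cl2, −78 °C; PPh3) should give (S)-5-[(tert-butyldimethylsilyl)oxy]hexanal F3. Still–Gennari olefination (methyl bis(2,2,2-trifluoroethyl)phosphonoacetate, KHMDS, 18-crown-6, THF, −78 °C) should give methyl (2Z,7S)-7-[(tert-butyldimethylsilyl)oxy]oct-2-enoate F4 under kinetic Z control. DIBAL-H reduction (CH2Cl2, −78 °C) should then give 12.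

Step 2. The aryl Grignard/alkyl bromide coupling may be sluggish, with substitution at both ends of the dibromide, biaryl formation or reduction of the Grignard reagent competing. The fallback sets out from 2 and comes back at 6, bypassing 5. Sonogashira coupling of 2 with hept-6-yn-1-ol (PdCl2(PPh3)2, CuI, Et3N, 60 °C) should give 7-[3,5-bis(methoxymethoxy)phenyl]hept-6-yn-1-ol F5. Hydrogenation (H2, Pd/C, EtOAc) should give 7-[3,5-bis(methoxymethoxy)phenyl]heptan-1-ol F6. Iodination (I2, PPh3, imidazole, CH2Cl2, 0 °C) should then give 6.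

**Further compounds**
F1 | step 8 | 1,3-bis(methoxymethoxy)-5-(non-8-yn-1-yl)benzene | C#CCCCCCCCc1cc(OCOC)cc(OCOC)c1
F2 | step 8 | tert-butyl{[(2S,6Z)-17-[3,5-bis(methoxymethoxy)phenyl]heptadec-6-en-9-yn-2-yl]oxy}dimethylsilane | C[C@H](O[Si](C)(C)C(C)(C)C)CCC/C=C\CC#CCCCCCCCc1cc(OCOC)cc(OCOC)c1
F3 | step 6 | (S)-5-[(tert-butyldimethylsilyl)oxy]hexanal | C[C@H](O[Si](C)(C)C(C)(C)C)CCCC=O
F4 | step 6 | methyl (2Z,7S)-7-[(tert-butyldimethylsilyl)oxy]oct-2-enoate | C[C@H](O[Si](C)(C)C(C)(C)C)CCC/C=C\C(=O)OC
F5 | step 2 | 7-[3,5-bis(methoxymethoxy)phenyl]hept-6-yn-1-ol | COCOc1cc(C#CCCCCCO)cc(OCOC)c1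
F6 | step 2 | 7-[3,5-bis(methoxymethoxy)phenyl]heptan-1-ol | COCOc1cc(CCCCCCCO)cc(OCOC)c1
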